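## Analysis of the target

The target is an unsymmetrical bis(flavan-3,4-diol). Each half is a 2-aryl-chromane with a catechol on ring A (O-7, O-8), a 4-hydroxyphenyl ring B on C2 and a free 3-OH, and the halves are joined by one ether oxygen between their C4 atoms. From the SMILES, the first half (unit A) is (2R,3R,4R), all-cis around ring C, and the second half (unit B) is (2S,3R,4R), 2,3-trans-3,4-cis. The halves share the (3R,4R) pair and differ only at C2, so the molecule is a pair of C2 epimers and cannot come from a homodimerisation.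

Each ether carbon is benzylic, para to O-7 and ortho to O1. Either C4–O bond therefore ionises easily with acid and, once O-7 is free, with base through a para-quinone methide. C2 is a 4-hydroxybenzylic ether that can epimerise by ring opening, and the catechols are oxidation-prone.

The main difficulty is C4 of unit A. A nucleophile adds to a flavan C4 cation trans to the 2-aryl group. That is what unit B needs, but unit A has the ether oxygen cis to both the 2-aryl group and O-3. In addition, the ether joins two hindered secondary carbons of nearly equal acid lability, so the activation must single out one C4.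

## Retrosynthetic reasoning

**18 to 17.** The six phenols are masked as benzyl ethers and freed last by neutral hydrogenolysis. The two secondary hydroxyls of 17 are already free, so the final step only has to cleave aryl–O–CH2Ph bonds, which react much faster than the hindered dialkyl benzylic ether.

**17 to 15 (key disconnection).** The C4–O bond of unit A is cut, not that of unit B. Unit B's C4–O bond has the configuration that a syn-dihydroxylation anti to the aryl group gives directly, so it is kept. Unit A's C4–O bond is the contra-steric one, and it is formed by delivering unit B's oxygen from a temporary dimethylsilylene tether on the cis O-3 of unit A. The C4 cation is made by DDQ hydride abstraction from the C4 methylene of unit A. This oxidative activation leaves the equally acid-labile C4–O bond of unit B untouched, and the unit A precursor needs no C4 oxygen at all.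

**15 to 13 and 8.** The two Si–O bonds are cut. The silaketal is assembled stepwise from the 2,3-cis flavan-3-ol 13 and the unit B alcohol 8, whose only free hydroxyl is the one at C4.

**8 to 7 to 6.** The O-3 silyl group of 8 is removed to give diol 7. Both C–O bonds of 7 are then cut back to the C3=C4 double bond of flavene 6, which a substrate-controlled OsO4 dihydroxylation anti to the 2-aryl group should convert into the (3R,4R) diol.

**13 to 12 to 11 to 9.** The cis 3-OH of 13 comes from hydride addition to ketone 12 anti to the 2-aryl group. Ketone 12 comes from the trans alcohol 11, and 11 from hydroboration of the enantiomeric flavene 9.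

**6 and 9 to 4 and 5.** The C2–aryl bond is cut in both series. One racemic chromene acetal 4 is coupled with boronic acid 5 under nickel catalysis with either antipode of one chiral ligand. This mirrors the target, whose halves differ only at C2.

**4 to 2 to 1.** Daphnetin 1 already contains ring A with O-7 and O-8, O1 and the C2–C3–C4 chain. Benzylation, lactone-to-lactol reduction and acetalisation give 4.

## Alternatives that were turned down

**Alternative 1:** the textbook cut of the C4–O bond of unit B, made intermolecularly. Tetra-O-benzyl-ent-oritin A2 would be oxidised at C4 with DDQ (or a 4-alkoxy derivative ionised with a Lewis acid) and the cation captured by the all-cis alcohol A1. The 2,4-trans preference would set C4 of unit B correctly. It was turned down for three reasons: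
- A1 already carries the contra-steric all-cis triad. Making it from a 2,3-cis flavan-3-ol takes protection, C4 hydroxylation (wrong epimer), oxidation and reduction, which adds about four steps to the longest branch.
- The nucleophile is a hindered secondary alcohol that must compete bimolecularly, and its own carbinol C–H and C4–O bond are open to DDQ and to acid.
- The reverse pairing, with unit A as the cation, gives the C4 epimer.

**Alternative 2:** two-directional synthesis with late symmetry breaking. Self-condensation of a single (2S,3R,4R) monomer, followed by liberation of the 4'-phenols, would give the C2-symmetric homodimer A3. Mild base would then open one ring C through the ring B para-quinone methide (O1–C2 heterolysis), and reclosure from the other face would invert one C2. This is the shortest route, but it was turned down: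
- The epimerisation is reversible and nothing stops it after one inversion, so at best a statistical mixture of A3, the mono-inverted and the bis-inverted dimer results.
- The position of the 2,3-trans/all-cis equilibrium is unknown and probably favours trans.
- The ring-opened phenoxide sits ortho to the C4 ether and can expel the other unit as an alkoxide.

**Alternative 3:** cutting O1–C2 and C3–C4 of ring C of unit A. An ortho-quinone methide A4, carrying unit B on the methide oxygen, would undergo an inverse-demand hetero-Diels–Alder reaction with the (Z)-enol acetate A5. An endo transition state would close ring C and set all three stereocentres at once. It was turned down because four selectivities are uncontrolled: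
- The enol oxygen polarises A5 against the required regiochemistry.
- The methide geometry is not fixed.
- Endo/exo selection is not secured.
- Facial selectivity would rest only on the remote stereocentres of unit B.

In addition, generating A4 from an acetal would ionise the very C–O bond that has to survive.

Key step: step 11

## Route

Assumption: the (R,R)-ligand is taken to give the (R)-flavene 6 and its antipode the (S)-flavene 9; if the sense of induction is the reverse, the two ligand antipodes are exchanged between steps 3 and 6.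

Step 1
Reactants: 1 daphnetin (7,8-dihydroxy-2H-chromen-2-one)
Product: 2 7,8-bis(benzyloxy)-2H-chromen-2-one
Conditions: BnBr, K2CO3, DMF, 60 °C
Reagents that add atoms: benzyl bromide, BrCc1ccccc1
Why: Williamson etherification of both catechol hydroxyls; the lactone is inert to carbonate in DMF.

Step 2
Reactants: 2 7,8-bis(benzyloxy)-2H-chromen-2-one
Product: 4 7,8-bis(benzyloxy)-2-ethoxy-2H-chromene (racemic acetal), via lactol 3 (not isolated)
Conditions: i-Bu2AlH, CH2Cl2, −78 °C; then EtOH, PPTS, rt
Reagents that add atoms: ethanol, CCO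
Why: Partial reduction of the coumarin lactone to the lactol, then acid-catalysed acetalisation through the benzopyrylium ion; the C2 configuration of 4 is irrelevant because the next step ionises this centre.

Step 3
Reactants: 4 7,8-bis(benzyloxy)-2-ethoxy-2H-chromene; 5 [4-(benzyloxy)phenyl]boronic acid
Product: 6 (2R)-7,8-bis(benzyloxy)-2-[4-(benzyloxy)phenyl]-2H-chromene
Conditions: Ni(cod)2 (cat.), (R,R)-TADDOL-derived phosphonite ligand (cat.), dioxane/t-AmOH, rt
Reagents that add atoms: none
Why: Enantioselective nickel-catalysed Suzuki-type coupling of a chromene acetal: zerovalent nickel ionises the allylic C2–OEt bond of both enantiomers of 4 to one nickel-bound benzopyrylium species, and the chiral ligand sets C2 in the aryl transfer. The expelled ethoxide activates the boronic acid, so no base is needed.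

Step 4
Reactants: 6 (2R)-7,8-bis(benzyloxy)-2-[4-(benzyloxy)phenyl]-2H-chromene
Product: 7 (2S,3R,4R)-7,8-bis(benzyloxy)-2-[4-(benzyloxy)phenyl]chromane-3,4-diol (2,3-trans-3,4-cis)
Conditions: OsO4 (cat.), NMO, acetone/H2O, 0 °C to rt
Reagents that add atoms: osmium tetroxide (catalytic oxygen carrier), O=[Os](=O)(=O)=O; N-methylmorpholine N-oxide, C[N+]1([O-])CCOCC1; water, O
Why: Catalytic syn-dihydroxylation of the C3=C4 bond from the face opposite the 2-aryl group, which sets C3 and C4 (both R) in one operation. The C2 descriptor changes from R to S only because C3 now outranks the aryl group.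

Step 5
Reactants: 7 (2S,3R,4R)-7,8-bis(benzyloxy)-2-[4-(benzyloxy)phenyl]chromane-3,4-diol
Product: 8 (2S,3R,4R)-7,8-bis(benzyloxy)-2-[4-(benzyloxy)phenyl]-3-[(tert-butyldimethylsilyl)oxy]chroman-4-ol
Conditions: TBSCl (1 equiv), imidazole, DMF, −20 to 0 °C
Reagents that add atoms: tert-butyldimethylsilyl chloride, CC(C)(C)[Si](C)(C)Cl
Why: Regioselective silylation of the equatorial 3-OH over the pseudoaxial benzylic 4-OH, which is shielded by the peri C5–H. A silyl ether is chosen because it cannot participate at C4 and leaves with the tether in step 11.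

Step 6
Reactants: 4 7,8-bis(benzyloxy)-2-ethoxy-2H-chromene; 5 [4-(benzyloxy)phenyl]boronic acid
Product: 9 (2S)-7,8-bis(benzyloxy)-2-[4-(benzyloxy)phenyl]-2H-chromene
Conditions: Ni(cod)2 (cat.), (S,S)-TADDOL-derived phosphonite ligand (cat.), dioxane/t-AmOH, rt
Reagents that add atoms: none
Why: The same stereoconvergent nickel-catalysed coupling as step 3 with the antipodal ligand, giving the enantiomeric flavene for unit A.

Step 7
Reactants: 9 (2S)-7,8-bis(benzyloxy)-2-[4-(benzyloxy)phenyl]-2H-chromene
Product: 11 (2R,3S)-7,8-bis(benzyloxy)-2-[4-(benzyloxy)phenyl]chroman-3-ol (2,3-trans), via alkylborane 10 (not isolated)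
Conditions: 9-BBN, THF, 60 °C; then NaOH, H2O2, 0 °C to rt
Reagents that add atoms: hydrogen peroxide, OO
Why: Hydroboration–oxidation: boron adds to C3 (remote from the arene) on the face opposite the 2-aryl group, and oxidation with retention gives the 2,3-trans alcohol.

Step 8
Reactants: 11 (2R,3S)-7,8-bis(benzyloxy)-2-[4-(benzyloxy)phenyl]chroman-3-ol
Product: 12 (2R)-7,8-bis(benzyloxy)-2-[4-(benzyloxy)phenyl]chroman-3-one
Conditions: Dess–Martin periodinane, NaHCO3, CH2Cl2, 0 °C to rt
Reagents that add atoms: none
Why: Buffered Dess–Martin oxidation; the nearly neutral medium should keep the enolisable C2 centre intact, and the ketone is used at once.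

Step 9
Reactants: 12 (2R)-7,8-bis(benzyloxy)-2-[4-(benzyloxy)phenyl]chroman-3-one
Product: 13 (2R,3R)-7,8-bis(benzyloxy)-2-[4-(benzyloxy)phenyl]chroman-3-ol (2,3-cis)
Conditions: LiBH(s-Bu)3, LiBr, THF, −78 °C
Reagents that add atoms: none
Why: The bulky hydride attacks the ketone from the face opposite the equatorial 2-aryl group, giving the axial 3-OH cis to the aryl group (3R).

Step 10
Reactants: 13 (2R,3R)-7,8-bis(benzyloxy)-2-[4-(benzyloxy)phenyl]chroman-3-ol; 8 (2S,3R,4R)-7,8-bis(benzyloxy)-2-[4-(benzyloxy)phenyl]-3-[(tert-butyldimethylsilyl)oxy]chroman-4-ol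
Product: 15 mixed dimethylsilylene bis-ether (silaketal) joining O-3 of 13 to O-4 of 8 with all stereocentres as in 13 and 8, via chlorosilyl ether 14 (not isolated)
Conditions: 13, n-BuLi, THF, −78 °C; Me2SiCl2 (excess), to rt; evaporate; then 8, imidazole, THF, rt
Reagents that add atoms: dichlorodimethylsilane, C[Si](C)(Cl)Cl
Why: Stepwise silaketal formation: the lithium alkoxide of 13 with excess dichlorosilane gives only the monochlorosilyl ether, the volatile excess is removed, and 8 is silylated under mild base so that its silyl group does not migrate. No stereocentre is touched.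

Step 11
Reactants: 15 mixed dimethylsilylene bis-ether of 13 (O-3) and 8 (O-4)
Product: 17 (2R,3R,4R)-7,8-bis(benzyloxy)-2-[4-(benzyloxy)phenyl]-4-{[(2S,3R,4R)-7,8-bis(benzyloxy)-2-[4-(benzyloxy)phenyl]-3-hydroxychroman-4-yl]oxy}chroman-3-ol, via aryloxysilyl ether 16 (not isolated)
Conditions: DDQ, 2,6-dichloropyridine, 4 Å MS, CH2Cl2 (high dilution), 0 °C to rt; then Bu4NF, AcOH, THF, rt
Reagents that add atoms: none
Why: Proposed new method: DDQ should abstract the axial hydride from the C4 methylene of unit A, the only benzylic CH2 that is para to an alkoxy group (O-7) and ortho to the ring oxygen, to give a para-quinone-methide-type C4 cation; this is the first event of the known DDQ-mediated C4 alkoxylation of O-benzylated flavan-3-ols. The silaketal oxygen that carries unit B is held under ring C by the axial O-3–Si bond and should close on C4 in a 5-exo-trig manner to a transient cis-fused 1,3-dioxa-2-silolane oxonium ring, the closest known reaction being silicon-tethered intramolecular aglycon delivery to oxocarbenium ions for 1,2-cis glycosides. Silyl transfer from this oxonium to the hydroquinone anion of reduced DDQ opens the ring again to 16, and fluoride then removes the tether residue and the silyl ether of unit B. The new stereocentre, C4 of unit A, is fixed by the tether: the oxygen must enter cis to O-3 and to the 2-aryl group (4R), the opposite of the 2,4-trans outcome of untethered capture. C4 of unit B is not formed here and keeps the configuration set in step 4, because its remaining hydrogen is pseudoequatorial and poorly aligned with the arene for hydride abstraction and no acid is present to ionise its C–O bond. The step needs site selectivity of hydride abstraction (the C4–H2 of unit A over the two C2–H bonds and the C4–H of unit B) and intramolecular over intermolecular capture; the double activation and axial alignment of the unit A C4–H, the sieves and the dilution should secure both. If the oxonium instead releases the stabilised C4 cation of unit B, recapture by the resulting 3,4-O-silylene oxygen of unit A on the 2,4-trans face of unit B leads to the same product.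

Step 12
Reactants: 17 hexa-O-benzyl ether of the target
Product: 18 (2R,3R,4R)-2-(4-hydroxyphenyl)-4-{[(2S,3R,4R)-3,7,8-trihydroxy-2-(4-hydroxyphenyl)chroman-4-yl]oxy}chromane-3,7,8-triol (target)
Conditions: H2 (1 atm), Pd/C, EtOAc/MeOH, rt
Reagents that add atoms: none
Why: Hydrogenolysis of six aryl benzyl ethers under neutral conditions; aryl–O–CH2Ph bonds should cleave much faster than the hindered secondary C4–O–C4 ether and the O1–C2 bonds, so the reaction is stopped as soon as the last benzyl group is gone. No stereocentre is touched.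

## Compound list

1 | daphnetin (7,8-dihydroxy-2H-chromen-2-one) | O=C1C=Cc2ccc(O)c(O)c2O1 | starting material
2 | 7,8-bis(benzyloxy)-2H-chromen-2-one | O=C1C=Cc2ccc(OCc3ccccc3)c(OCc3ccccc3)c2O1 | intermediate
3 | 7,8-bis(benzyloxy)-2H-chromen-2-ol (lactol, racemic) | OC1C=Cc2ccc(OCc3ccccc3)c(OCc3ccccc3)c2O1 | intermediate (not isolated)
4 | 7,8-bis(benzyloxy)-2-ethoxy-2H-chromene (racemic) | CCOC1C=Cc2ccc(OCc3ccccc3)c(OCc3ccccc3)c2O1 | intermediate
5 | [4-(benzyloxy)phenyl]boronic acid | OB(O)c1ccc(OCc2ccccc2)cc1 | starting material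
6 | (2R)-7,8-bis(benzyloxy)-2-[4-(benzyloxy)phenyl]-2H-chromene | C(c1ccccc1)Oc1ccc([C@@H]2Oc3c(ccc(OCc4ccccc4)c3OCc3ccccc3)C=C2)cc1 | intermediate
7 | (2S,3R,4R)-7,8-bis(benzyloxy)-2-[4-(benzyloxy)phenyl]chromane-3,4-diol | C(c1ccccc1)Oc1ccc([C@@H]2Oc3c(ccc(OCc4ccccc4)c3OCc3ccccc3)[C@@H](O)[C@H]2O)cc1 | intermediate
8 | (2S,3R,4R)-7,8-bis(benzyloxy)-2-[4-(benzyloxy)phenyl]-3-[(tert-butyldimethylsilyl)oxy]chroman-4-ol | C(c1ccccc1)Oc1ccc([C@@H]2Oc3c(ccc(OCc4ccccc4)c3OCc3ccccc3)[C@@H](O)[C@H]2O[Si](C)(C)C(C)(C)C)cc1 | intermediate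
9 | (2S)-7,8-bis(benzyloxy)-2-[4-(benzyloxy)phenyl]-2H-chromene | C(c1ccccc1)Oc1ccc([C@H]2Oc3c(ccc(OCc4ccccc4)c3OCc3ccccc3)C=C2)cc1 | intermediate
10 | 9-{7,8-bis(benzyloxy)-2-[4-(benzyloxy)phenyl]chroman-3-yl}-9-borabicyclo[3.3.1]nonane, boron trans to the 2-aryl group, C2 and C3 as in 11 | C(c1ccccc1)Oc1ccc([C@H]2Oc3c(ccc(OCc4ccccc4)c3OCc3ccccc3)C[C@@H]2B2C3CCCC2CCC3)cc1 | intermediate (not isolated)
11 | (2R,3S)-7,8-bis(benzyloxy)-2-[4-(benzyloxy)phenyl]chroman-3-ol | C(c1ccccc1)Oc1ccc([C@H]2Oc3c(ccc(OCc4ccccc4)c3OCc3ccccc3)C[C@@H]2O)cc1 | intermediate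
12 | (2R)-7,8-bis(benzyloxy)-2-[4-(benzyloxy)phenyl]chroman-3-one | C(c1ccccc1)Oc1ccc([C@H]2Oc3c(ccc(OCc4ccccc4)c3OCc3ccccc3)CC2=O)cc1 | intermediate
13 | (2R,3R)-7,8-bis(benzyloxy)-2-[4-(benzyloxy)phenyl]chroman-3-ol | C(c1ccccc1)Oc1ccc([C@H]2Oc3c(ccc(OCc4ccccc4)c3OCc3ccccc3)C[C@H]2O)cc1 | intermediate
14 | chloro(dimethyl)silyl ether of 13 at O-3 | C(c1ccccc1)Oc1ccc([C@H]2Oc3c(ccc(OCc4ccccc4)c3OCc3ccccc3)C[C@H]2O[Si](C)(C)Cl)cc1 | intermediate (not isolated)
15 | mixed dimethylsilylene bis-ether joining O-3 of 13 and O-4 of 8, stereocentres as in 13 and 8 | C(c1ccccc1)Oc1ccc([C@H]2Oc3c(ccc(OCc4ccccc4)c3OCc3ccccc3)C[C@H]2O[Si](C)(C)O[C@@H]2c3ccc(OCc4ccccc4)c(OCc4ccccc4)c3O[C@@H](c3ccc(OCc4ccccc4)cc3)[C@@H]2O[Si](C)(C)C(C)(C)C)cc1 | intermediate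
16 | ether 17 carrying a dimethyl(2,3-dichloro-5,6-dicyano-4-hydroxyphenoxy)silyl group on O-3 of unit A and the tert-butyldimethylsilyl group on O-3 of unit B | C(c1ccccc1)Oc1ccc([C@H]2Oc3c(ccc(OCc4ccccc4)c3OCc3ccccc3)[C@@H](O[C@@H]3c4ccc(OCc5ccccc5)c(OCc5ccccc5)c4O[C@@H](c4ccc(OCc5ccccc5)cc4)[C@@H]3O[Si](C)(C)C(C)(C)C)[C@H]2O[Si](C)(C)Oc2c(Cl)c(Cl)c(O)c(C#N)c2C#N)cc1 | intermediate (not isolated)
17 | (2R,3R,4R)-7,8-bis(benzyloxy)-2-[4-(benzyloxy)phenyl]-4-{[(2S,3R,4R)-7,8-bis(benzyloxy)-2-[4-(benzyloxy)phenyl]-3-hydroxychroman-4-yl]oxy}chroman-3-ol | C(c1ccccc1)Oc1ccc([C@H]2Oc3c(ccc(OCc4ccccc4)c3OCc3ccccc3)[C@@H](O[C@@H]3c4ccc(OCc5ccccc5)c(OCc5ccccc5)c4O[C@@H](c4ccc(OCc5ccccc5)cc4)[C@@H]3O)[C@H]2O)cc1 | intermediate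
18 | (2R,3R,4R)-2-(4-hydroxyphenyl)-4-{[(2S,3R,4R)-3,7,8-trihydroxy-2-(4-hydroxyphenyl)chroman-4-yl]oxy}chromane-3,7,8-triol | Oc1ccc([C@H]2Oc3c(ccc(O)c3O)[C@@H](O[C@@H]3c4ccc(O)c(O)c4O[C@@H](c4ccc(O)cc4)[C@@H]3O)[C@H]2O)cc1 | target

## Step count and least certain steps

Total step count: 12. Longest linear sequence: 9 steps (1, 2, 6, 7, 8, 9, 10, 11, 12); the unit B branch (steps 3 to 5) joins at step 10.

**Step 11 (key step, proposed new method).** Three processes are most likely to go wrong:
- hydride abstraction at a C2–H bond instead of the C4–H of unit A;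
- collapse of the transient silyloxonium by loss of the unit B cation, followed by elimination or capture by the reduced quinone;
- capture of the unit A cation by traces of water on the 2,4-trans face, with over-oxidation to the ketone.

The fallback uses known chemistry with the roles of the two units exchanged. It sets out from 13 and 8 and comes back at 17. Alcohol 13 is silylated (TBSCl, imidazole) to its 3-O-TBS ether F1. DDQ in wet CH2Cl2 hydroxylates C4 on the 2,4-trans face to the 4β-alcohol F2. Dess–Martin oxidation gives the 2,3-cis flavan-4-one F3. NaBH4 delivers hydride anti to the axial 3-silyloxy group to give the all-cis 4α-alcohol F4. Slow addition of 8 to an excess of F4 with catalytic Me3SiOTf and 4 Å sieves at low temperature ionises the pseudoaxial C4–OH of 8. The equatorial hydroxyl of F4 captures the cation on its 2,4-trans face to give the bis-silyl ether F5, and Bu4NF then gives 17.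

**Step 10.** Silaketal formation between two hindered secondary alcohols may be incomplete, may give symmetrical silaketals, or the product may hydrolyse on purification. The fallback replaces the silicon tether by a mixed acetal tether. It sets out from 13 and 8 and comes back at 17. Alcohol 13 is alkylated (NaH, 4-methoxybenzyl chloride) to the 3-O-(4-methoxybenzyl) ether F6. One equivalent of DDQ with 8 and 4 Å sieves oxidises the methoxybenzyl C–H, and the oxocarbenium ion is trapped by the 4-OH of 8 as the mixed 4-methoxybenzylidene acetal F7. More DDQ then generates the C4 cation of unit A, and the acetal oxygen bearing unit B is delivered cis to O-3. Aqueous work-up gives the ether F8, which still carries the silyl group on unit B, and Bu4NF gives 17.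

**Step 3 (and its mirror image, step 6).** The 8-benzyloxy group flanks the ring oxygen and may slow the ionisation of the acetal or erode the enantioselectivity. The fallback is a racemic synthesis with enzymatic resolution in which both enantiomers are used. It sets out from 4 and 5 and comes back at 11 and at 8. Coupling with Ni(cod)2/PPh3 gives the racemic flavene F9, and hydroboration–oxidation as in step 7 gives the racemic trans alcohol F10. Lipase-mediated acetylation (immobilised Candida antarctica lipase B, vinyl acetate) separates the enantiomers. On the assumption that the (2S,3R)-alcohol reacts faster, it is obtained as the acetate F11, and the (2R,3S)-alcohol is recovered as 11 for step 8. Methanolysis of F11 (K2CO3, MeOH) gives the (2S,3R)-alcohol F12, which is silylated to F13 and hydroxylated at C4 with DDQ in wet CH2Cl2 on the 2,4-trans face to give 8.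

**Step 5.** The two hydroxyl groups may be poorly discriminated, or the silyl group may migrate to O-4. The fallback differentiates them by the unique solvolytic lability of the benzylic C4–O bond. It sets out from 7 and comes back at 8. PPTS in methanol at low temperature exchanges only the C4 hydroxyl through the C4 cation, with re-entry on the 2,4-trans face, to give the 4-O-methyl ether F14. The remaining 3-OH is silylated (TBSOTf, 2,6-lutidine) to F15. PPTS in aqueous THF then hydrolyses the benzylic methyl ether through the same cation to give 8.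

## Further compounds

F1 | step 11 | (2R,3R)-7,8-bis(benzyloxy)-2-[4-(benzyloxy)phenyl]-3-[(tert-butyldimethylsilyl)oxy]chromane | C(c1ccccc1)Oc1ccc([C@H]2Oc3c(ccc(OCc4ccccc4)c3OCc3ccccc3)C[C@H]2O[Si](C)(C)C(C)(C)C)cc1
F2 | step 11 | (2R,3R,4S)-7,8-bis(benzyloxy)-2-[4-(benzyloxy)phenyl]-3-[(tert-butyldimethylsilyl)oxy]chroman-4-ol (2,4-trans) | C(c1ccccc1)Oc1ccc([C@H]2Oc3c(ccc(OCc4ccccc4)c3OCc3ccccc3)[C@H](O)[C@H]2O[Si](C)(C)C(C)(C)C)cc1
F3 | step 11 | (2R,3S)-7,8-bis(benzyloxy)-2-[4-(benzyloxy)phenyl]-3-[(tert-butyldimethylsilyl)oxy]chroman-4-one (2,3-cis) | C(c1ccccc1)Oc1ccc([C@H]2Oc3c(ccc(OCc4ccccc4)c3OCc3ccccc3)C(=O)[C@H]2O[Si](C)(C)C(C)(C)C)cc1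
F4 | step 11 | (2R,3R,4R)-7,8-bis(benzyloxy)-2-[4-(benzyloxy)phenyl]-3-[(tert-butyldimethylsilyl)oxy]chroman-4-ol (all-cis) | C(c1ccccc1)Oc1ccc([C@H]2Oc3c(ccc(OCc4ccccc4)c3OCc3ccccc3)[C@@H](O)[C@H]2O[Si](C)(C)C(C)(C)C)cc1
F5 | step 11 | bis(tert-butyldimethylsilyl) ether of 17 at O-3 of both units | C(c1ccccc1)Oc1ccc([C@H]2Oc3c(ccc(OCc4ccccc4)c3OCc3ccccc3)[C@@H](O[C@@H]3c4ccc(OCc5ccccc5)c(OCc5ccccc5)c4O[C@@H](c4ccc(OCc5ccccc5)cc4)[C@@H]3O[Si](C)(C)C(C)(C)C)[C@H]2O[Si](C)(C)C(C)(C)C)cc1
F6 | step 10 | (2R,3R)-7,8-bis(benzyloxy)-2-[4-(benzyloxy)phenyl]-3-[(4-methoxybenzyl)oxy]chromane | C(c1ccccc1)Oc1ccc([C@H]2Oc3c(ccc(OCc4ccccc4)c3OCc3ccccc3)C[C@H]2OCc2ccc(OC)cc2)cc1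
F7 | step 10 | mixed 4-methoxybenzylidene acetal joining O-3 of 13 and O-4 of 8 (both epimers at the acetal carbon) | C(c1ccccc1)Oc1ccc([C@H]2Oc3c(ccc(OCc4ccccc4)c3OCc3ccccc3)C[C@H]2OC(c2ccc(OC)cc2)O[C@@H]2c3ccc(OCc4ccccc4)c(OCc4ccccc4)c3O[C@@H](c3ccc(OCc4ccccc4)cc3)[C@@H]2O[Si](C)(C)C(C)(C)C)cc1
F8 | step 10 | tert-butyldimethylsilyl ether of 17 at O-3 of unit B | C(c1ccccc1)Oc1ccc([C@H]2Oc3c(ccc(OCc4ccccc4)c3OCc3ccccc3)[C@@H](O[C@@H]3c4ccc(OCc5ccccc5)c(OCc5ccccc5)c4O[C@@H](c4ccc(OCc5ccccc5)cc4)[C@@H]3O[Si](C)(C)C(C)(C)C)[C@H]2O)cc1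
F9 | step 3 | racemic 7,8-bis(benzyloxy)-2-[4-(benzyloxy)phenyl]-2H-chromene | C(c1ccccc1)Oc1ccc(C2Oc3c(ccc(OCc4ccccc4)c3OCc3ccccc3)C=C2)cc1
F10 | step 3 | racemic trans-7,8-bis(benzyloxy)-2-[4-(benzyloxy)phenyl]chroman-3-ol (1:1 mixture of 11 and F12) | C(c1ccccc1)Oc1ccc([C@H]2Oc3c(ccc(OCc4ccccc4)c3OCc3ccccc3)C[C@@H]2O)cc1.C(c1ccccc1)Oc1ccc([C@@H]2Oc3c(ccc(OCc4ccccc4)c3OCc3ccccc3)C[C@H]2O)cc1
F11 | step 3 | (2S,3R)-7,8-bis(benzyloxy)-2-[4-(benzyloxy)phenyl]chroman-3-yl acetate | C(c1ccccc1)Oc1ccc([C@@H]2Oc3c(ccc(OCc4ccccc4)c3OCc3ccccc3)C[C@H]2OC(C)=O)cc1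
F12 | step 3 | (2S,3R)-7,8-bis(benzyloxy)-2-[4-(benzyloxy)phenyl]chroman-3-ol | C(c1ccccc1)Oc1ccc([C@@H]2Oc3c(ccc(OCc4ccccc4)c3OCc3ccccc3)C[C@H]2O)cc1
F13 | step 3 | (2S,3R)-7,8-bis(benzyloxy)-2-[4-(benzyloxy)phenyl]-3-[(tert-butyldimethylsilyl)oxy]chromane | C(c1ccccc1)Oc1ccc([C@@H]2Oc3c(ccc(OCc4ccccc4)c3OCc3ccccc3)C[C@H]2O[Si](C)(C)C(C)(C)C)cc1
F14 | step 5 | (2S,3R,4R)-7,8-bis(benzyloxy)-2-[4-(benzyloxy)phenyl]-4-methoxychroman-3-ol | C(c1ccccc1)Oc1ccc([C@@H]2Oc3c(ccc(OCc4ccccc4)c3OCc3ccccc3)[C@@H](OC)[C@H]2O)cc1
F15 | step 5 | (2S,3R,4R)-7,8-bis(benzyloxy)-2-[4-(benzyloxy)phenyl]-3-[(tert-butyldimethylsilyl)oxy]-4-methoxychromane | C(c1ccccc1)Oc1ccc([C@@H]2Oc3c(ccc(OCc4ccccc4)c3OCc3ccccc3)[C@@H](OC)[C@H]2O[Si](C)(C)C(C)(C)C)cc1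
A1 | alternative 1 | (2R,3R,4R)-3,7,8-tris(benzyloxy)-2-[4-(benzyloxy)phenyl]chroman-4-ol (all-cis) | C(c1ccccc1)Oc1ccc([C@H]2Oc3c(ccc(OCc4ccccc4)c3OCc3ccccc3)[C@@H](O)[C@H]2OCc2ccccc2)cc1
A2 | alternative 1 | (2S,3R)-3,7,8-tris(benzyloxy)-2-[4-(benzyloxy)phenyl]chromane | C(c1ccccc1)Oc1ccc([C@@H]2Oc3c(ccc(OCc4ccccc4)c3OCc3ccccc3)C[C@H]2OCc2ccccc2)cc1
A3 | alternative 2 | bis[(2S,3R,4R)-7,8-bis(benzyloxy)-3-hydroxy-2-(4-hydroxyphenyl)chroman-4-yl] ether (C2-symmetric homodimer) | Oc1ccc([C@@H]2Oc3c(ccc(OCc4ccccc4)c3OCc3ccccc3)[C@@H](O[C@@H]3c4ccc(OCc5ccccc5)c(OCc5ccccc5)c4O[C@@H](c4ccc(O)cc4)[C@@H]3O)[C@H]2O)cc1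
A4 | alternative 3 | ortho-quinone methide: 2,3-bis(benzyloxy)-6-(alkoxymethylidene)cyclohexa-2,4-dien-1-one whose alkoxy group is the 4-oxy residue of 8 | O=C1C(OCc2ccccc2)=C(OCc2ccccc2)C=CC1=CO[C@@H]1c2ccc(OCc3ccccc3)c(OCc3ccccc3)c2O[C@@H](c2ccc(OCc3ccccc3)cc2)[C@@H]1O[Si](C)(C)C(C)(C)C
A5 | alternative 3 | (Z)-2-[4-(benzyloxy)phenyl]ethenyl acetate | CC(=O)O/C=C\c1ccc(OCc2ccccc2)cc1
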